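## Retrosynthetic overview

1. Target 39 ⇐ C20 CH2OH → CO2H, ene-type chlorination of the C5=C6 alkene bearing the C16 methyl (gives 6-Cl and the 5(16)-methylene), and three late acetates.
2. Lactone ring D and the C2, C7 and C9 carbinols ⇐ one relay of hydroxyl-directed reductions on tri-ketone 32, then lactonisation.
3. Oxocane ring B (C3–C4 bond) ⇐ bridging intramolecular Mukaiyama-type C-glycosylation of a 6-methoxypyranone by a tethered enol silane (new step); C8–C9 ⇐ aldol of the pyranone enolate with ring-A aldehyde 16.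
4. Pyranone ring C ⇐ Achmatowicz oxidative ring expansion of an Evans-aldol furyl carbinol (furfural + propanoyl unit).
5. Ring A ⇐ catalytic asymmetric Diels–Alder of enal 3 with 1-acetoxybutadiene. Ring order: A, then C (ring expansion), then B, then D.

Assumption: positions are cited with the briarane numbering of the target (ring A = C1, C10–C14; C15 = CH3 on C1; C16 on C5; C17/C18 = CH(CH3) of the lactone; C19 = lactone C=O; C20 on C11), and "as in 39" means the configuration fixed by the SMILES.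

## Route

Step 1
Reactants: 1 propanal; 2 2,2-dimethoxyacetaldehyde
Product: 3 (E)-4,4-dimethoxy-2-methylbut-2-enal
Conditions: pyrrolidine (10 mol %), AcOH (10 mol %), toluene, 60 °C
Reagents that add atoms: none
Why: Amine-catalysed crossed aldol condensation in which only propanal can enolise and the glyoxal mono-acetal is the acceptor, dehydration giving the conjugated E-enal.

Step 2
Reactants: 3 (E)-4,4-dimethoxy-2-methylbut-2-enal; 4 (E)-buta-1,3-dien-1-yl acetate
Product: 5 (1S,5S,6R)-5-(dimethoxymethyl)-6-formyl-6-methylcyclohex-2-en-1-yl acetate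
Conditions: (R)-o-tolyl-CBS oxazaborolidine·HNTf2 (20 mol %), CH2Cl2, −78 → −40 °C
Reagents that add atoms: none
Why: Lewis-acid-catalysed Diels–Alder reaction in which the 1-acetoxy diene adds "ortho" and endo (14-OAc cis to the formyl group), the E-dienophile puts the C9 acetal trans to the formyl group, and the chiral oxazaborolidinium shields one enal face to fix C1, C10 and C14 (the antipodal catalyst is used if the facial sense must be reversed).

Step 3
Reactants: 5 (1S,5S,6R)-5-(dimethoxymethyl)-6-formyl-6-methylcyclohex-2-en-1-yl acetate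
Product: 6 (1S,5S,6S)-5-(dimethoxymethyl)-6-(1-hydroxyethyl)-6-methylcyclohex-2-en-1-yl acetate (both C2 epimers)
Conditions: MeMgBr (1.1 equiv), THF, −78 °C; sat. NH4Cl at −78 °C
Reagents that add atoms: methylmagnesium bromide, C[Mg]Br
Why: Chemoselective Grignard 1,2-addition to the aldehyde at low temperature (acetate and acetal untouched), the new carbinol centre being erased in step 4.

Step 4
Reactants: 6 (1S,5S,6S)-5-(dimethoxymethyl)-6-(1-hydroxyethyl)-6-methylcyclohex-2-en-1-yl acetate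
Product: 7 (1S,5S,6R)-6-acetyl-5-(dimethoxymethyl)-6-methyl-4-oxocyclohex-2-en-1-yl acetate
Conditions: CrO3 (15 equiv), 3,5-dimethylpyrazole (15 equiv), CH2Cl2, −20 °C
Reagents that add atoms: chromium trioxide, O=[Cr](=O)=O
Why: Cr(VI)/3,5-dimethylpyrazole oxidises the secondary alcohol to the methyl ketone and, as an allylic oxidation, the only allylic CH2 (C11) to the enone, with no stereocentre made and C10 keeping its more stable equatorial acetal.

Step 5
Reactants: 7 (1S,5S,6R)-6-acetyl-5-(dimethoxymethyl)-6-methyl-4-oxocyclohex-2-en-1-yl acetate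
Product: 10 (1S,5S,6R)-5-(dimethoxymethyl)-6-methyl-4-oxo-6-[2-(triethylsilyloxy)acetyl]cyclohex-2-en-1-yl acetate, via lithium enolate 8 (not isolated), via silyl enol ether 9 (not isolated)
Conditions: LDA (1.1 equiv), THF, −78 °C; Et3SiCl; then mCPBA, NaHCO3, CH2Cl2, −20 → 0 °C
Reagents that add atoms: chlorotriethylsilane, CC[Si](Cl)(CC)CC; 3-chloroperbenzoic acid, OOC(=O)c1cccc(Cl)c1
Why: Kinetic deprotonation occurs at the methyl ketone (the enone has only a hindered tertiary α′-H) and Rubottom oxidation of the silyl enol ether with 1,4-silyl shift installs the C3 oxygen as its TES ether, no stereocentre being formed.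

Step 6
Reactants: 10 (1S,5S,6R)-5-(dimethoxymethyl)-6-methyl-4-oxo-6-[2-(triethylsilyloxy)acetyl]cyclohex-2-en-1-yl acetate
Product: 11 (1S,2R,3S)-3-(dimethoxymethyl)-2-methyl-4-oxo-2-[2-(triethylsilyloxy)acetyl]cyclohexyl acetate
Conditions: H2 (1 atm), 5% Rh/Al2O3, EtOAc, 23 °C
Reagents that add atoms: none
Why: Catalytic hydrogenation of the enone C=C, Rh/Al2O3 being chosen to avoid hydrogenolysis of the γ-acetoxy group, with no stereocentre formed.

Step 7
Reactants: 11 (1S,2R,3S)-3-(dimethoxymethyl)-2-methyl-4-oxo-2-[2-(triethylsilyloxy)acetyl]cyclohexyl acetate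
Product: 12 the 11-methylidene analogue of 11 (C11=C20H2; C1, C10, C14 as in 11)
Conditions: Ph3P=CH2 (salt-free, 1.1 equiv), THF, −78 → 0 °C
Reagents that add atoms: methylenetriphenylphosphorane, C=P(c1ccccc1)(c1ccccc1)c1ccccc1
Why: Wittig methylenation of the more reactive cyclohexanone (the neopentyl α-silyloxy ketone at C2 is far more hindered), C10 remaining in its thermodynamically preferred configuration.

Step 8
Reactants: 12 the 11-methylidene analogue of 11
Product: 13 ring-A 11,20-diol (11-OH tertiary and cis to 14-OAc, C20 = CH2OH; C3-OTES ketone and C9 acetal retained)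
Conditions: OsO4 (2 mol %), NMO (1.5 equiv), acetone/H2O (5:1), 23 °C
Reagents that add atoms: N-methylmorpholine N-oxide, C[N+]1([O-])CCOCC1; water, O
Why: Upjohn dihydroxylation of the only alkene, OsO4 adding anti to the adjacent C10 acetal substituent and to the axial C1 methyl so that the new C11 hydroxyl is cis to 14-OAc as in the target.

Step 9
Reactants: 13 ring-A 11,20-diol
Product: 14 20-O-tert-butyldiphenylsilyl ether of 13 (11-OH free)
Conditions: TBDPSCl (1.1 equiv), imidazole, DMF, 0 °C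
Reagents that add atoms: tert-butylchlorodiphenylsilane, CC(C)(C)[Si](Cl)(c1ccccc1)c1ccccc1
Why: Selective silylation of the primary alcohol, the tertiary 11-OH being unreactive under these conditions.

Step 10
Reactants: 14 20-O-tert-butyldiphenylsilyl ether of 13
Product: 16 ring-A aldehyde (C9 = CHO on C10, 11-OTES, 20-OTBDPS, 14-OAc, C2 ketone with C3-OTES), via collidinium salt 15 (not isolated)
Conditions: Et3SiOTf (3 equiv), 2,4,6-collidine (4 equiv), CH2Cl2, 0 °C; then H2O
Reagents that add atoms: triethylsilyl trifluoromethanesulfonate, CC[Si](CC)(CC)OS(=O)(=O)C(F)(F)F; water, O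
Why: Fujioka acetal deprotection, in which Et3SiOTf/collidine turns the dimethyl acetal into a collidinium N,O-acetal that water hydrolyses to the aldehyde without acid (primary TES ether and ketone survive) while the tertiary 11-OH is silylated in the same operation, no stereocentre being touched.

Step 11
Reactants: 17 propanoyl chloride
Product: 18 (4R)-4-benzyl-3-propanoyl-1,3-oxazolidin-2-one
Conditions: (R)-4-benzyloxazolidin-2-one, n-BuLi, THF, −78 °C; then 17, −78 → 0 °C
Reagents that add atoms: (R)-4-benzyloxazolidin-2-one (auxiliary), O=C1N[C@H](Cc2ccccc2)CO1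
Why: N-Acylation of the lithiated Evans oxazolidinone with the acid chloride.

Step 12
Reactants: 18 (4R)-4-benzyl-3-propanoyl-1,3-oxazolidin-2-one; 19 furan-2-carbaldehyde (furfural)
Product: 21 (4R)-4-benzyl-3-[(2R,3R)-3-(furan-2-yl)-3-hydroxy-2-methylpropanoyl]-1,3-oxazolidin-2-one, via Z-boron enolate 20 (not isolated)
Conditions: Bu2BOTf (1.1 equiv), i-Pr2NEt, CH2Cl2, 0 °C; 19, −78 → 0 °C; pH 7 buffer, MeOH, 30% H2O2
Reagents that add atoms: none
Why: Evans syn-aldol reaction, the Z-boron enolate reacting through a Zimmerman–Traxler chair under auxiliary control to give the (2R,3R) syn adduct that fixes C17 and the furyl carbinol C8.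

Step 13
Reactants: 21 (4R)-4-benzyl-3-[(2R,3R)-3-(furan-2-yl)-3-hydroxy-2-methylpropanoyl]-1,3-oxazolidin-2-one
Product: 23 (4R)-4-benzyl-3-[(2R)-2-[(2R)-6-hydroxy-3-oxo-3,6-dihydro-2H-pyran-2-yl]propanoyl]-1,3-oxazolidin-2-one (anomer mixture), via ene-dione 22 (not isolated)
Conditions: NBS (1.05 equiv), NaHCO3, NaOAc, THF/H2O (4:1), 0 °C
Reagents that add atoms: water, O
Why: Achmatowicz rearrangement, in which bromonium-induced hydration of the furan gives the cis-ene-dione whose carbinol oxygen closes onto the remote carbonyl, expanding the five-membered furan into the six-membered pyranone (C4–C8 and O of ring C) with C8 untouched.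

Step 14
Reactants: 23 (4R)-4-benzyl-3-[(2R)-2-[(2R)-6-hydroxy-3-oxo-3,6-dihydro-2H-pyran-2-yl]propanoyl]-1,3-oxazolidin-2-one
Product: 24 (4R)-4-benzyl-3-[(2R)-2-[(2R,6S)-6-methoxy-3-oxo-3,6-dihydro-2H-pyran-2-yl]propanoyl]-1,3-oxazolidin-2-one
Conditions: HC(OMe)3 (3 equiv), BF3·OEt2 (10 mol %), CH2Cl2, −20 °C
Reagents that add atoms: trimethyl orthoformate, COC(OC)OC
Why: Acid-catalysed glycosidation through the pyranone oxocarbenium ion, the anomeric effect giving the 2,6-trans methyl glycoside (OMe axial and trans to the C8 side chain).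

Step 15
Reactants: 24 (4R)-4-benzyl-3-[(2R)-2-[(2R,6S)-6-methoxy-3-oxo-3,6-dihydro-2H-pyran-2-yl]propanoyl]-1,3-oxazolidin-2-one; 16 ring-A aldehyde
Product: 26 aldol adduct (pyranone with C4-OMe joined at its new quaternary C8 (R) to ring A through the C9 carbinol (9R); C17 imide chain on C8), via lithium enolate 25 (not isolated)
Conditions: LDA (1.1 equiv), 24 (1.1 equiv), THF, −78 °C, 30 min; 16, −78 °C, 1 h; AcOH quench at −78 °C
Reagents that add atoms: none
Why: Aldol addition of the kinetic α′-enolate of the enone (C8 is its only enolisable α-position and the α-branched imide is not deprotonated), the aldehyde entering anti to the pseudo-axial anomeric OMe to set the C8 quaternary centre and the closed chair transition state giving the 9R carbinol, which is oxidised at once in step 16 to forestall lactonisation onto the imide.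

Step 16
Reactants: 26 aldol adduct
Product: 27 C9 ketone of 26 (7,9-diketone with quaternary C8)
Conditions: Dess–Martin periodinane (1.5 equiv), NaHCO3, CH2Cl2, 0 → 23 °C
Reagents that add atoms: none
Why: Dess–Martin oxidation of the only free secondary alcohol, which removes the temporary C9 centre after it has relayed stereocontrol to C8.

Step 17
Reactants: 27 C9 ketone of 26
Product: 29 bridged tricycle (4,8-oxygen-bridged 11-oxabicyclo[5.3.1] B/C core fused to ring A; 2,7,9-triketone, C5=C6, 3-OTES on the convex face, 11-OTES, 14-OAc, 20-OTBDPS, C19 imide), via bis-silyl enediol ether 28 (not isolated)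
Conditions: Et3N (1.5 equiv), TMSOTf (1.3 equiv), CH2Cl2, −78 → 0 °C; dilute to 2 mM, TMSOTf (1.0 equiv), −78 → −30 °C; aq. NaHCO3
Reagents that add atoms: none
Why: Proposed new method: soft enolisation turns the C2 α-silyloxy ketone into its enol silane while TMSOTf ionises the anomeric OMe to the pyranone oxocarbenium ion, and the enol carbon C3, held on the axial C8 tether, attacks C4 on the tether face to close the eight-membered ring as a 1,3-diaxial bridge (C4 fixed by the tether, C3 placing its OTES on the convex face because the concave position under the pyran is blocked), the closest known reactions being intermolecular Mukaiyama C-glycosylation of Achmatowicz acetals and intramolecular acetal–enol silane cyclisation to eight-membered carbocycles.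

Step 18
Reactants: 29 bridged tricycle
Product: 32 5-methyl enone 3,11-diol (C16 methyl on C5, C5=C6–C7=O; 3-OH and 11-OH free; 2- and 9-ketones), via lithium enolate 30 (not isolated), via silylated methyl enone 31 (not isolated)
Conditions: Me2CuLi (from MeLi/CuI, 1.5 equiv), Et2O/THF, −78 °C; PhS(Cl)=N-t-Bu (2 equiv), −78 → 0 °C; then 1 M HCl/THF (1:4), 23 °C
Reagents that add atoms: lithium dimethylcuprate, [Li+].C[Cu-]C
Why: Gilman 1,4-addition to the enone followed by Mukaiyama dehydrogenation of the resulting enolate with the sulfinimidoyl chloride restores the enone with the C16 methyl on C5 (no stereocentre kept at C5), and the acidic finish cleaves both triethylsilyl ethers.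

Step 19
Reactants: 32 5-methyl enone 3,11-diol
Product: 34 lactone tetraol (C19–O–C7 γ-lactone; 2-, 3-, 9- and 11-OH free, all as in 39; 14-OAc; 20-OTBDPS; C5=C6 with C16 methyl), via pentaol imide 33 (not isolated)
Conditions: Me4NBH(OAc)3 (10 equiv), MeCN/AcOH (1:1), −30 → 23 °C; then CSA (0.2 equiv), toluene, 50 °C
Reagents that add atoms: none
Why: Evans–Saksena hydroxyl-directed reductions run as a relay: 3-OH delivers hydride to C2 from the convex face (trans-2,3-diol), 11-OH delivers to C9 (1,3-anti, 9S), and the new 9-OH, which lies under C7, delivers to the enone carbonyl from the concave face so that 7-OH is axial and cis to the C17 chain, where acid-catalysed lactonisation expels the auxiliary.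

Step 20
Reactants: 34 lactone tetraol
Product: 35 2,3,9,14-tetraacetate (11-OH free, 20-OTBDPS)
Conditions: Ac2O (6 equiv), pyridine, DMAP (0.1 equiv), CH2Cl2, 0 → 23 °C
Reagents that add atoms: acetic anhydride, CC(=O)OC(C)=O
Why: DMAP-catalysed acetylation of the three secondary alcohols, the tertiary 11-OH not being acylated under these conditions.

Step 21
Reactants: 35 2,3,9,14-tetraacetate
Product: 36 6-chloro-5(16)-ene (20-O-TBDPS analogue of 39 with CH2O at C20)
Conditions: Ca(OCl)2 (1.2 equiv), solid CO2, CH2Cl2/H2O, 0 °C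
Reagents that add atoms: hypochlorous acid (from calcium hypochlorite), OCl
Why: Ene-type chlorination with HOCl (Hegde–Wolinsky), Cl+ adding to C6 of the trisubstituted alkene from the open convex face (the concave face is covered by the five-carbon bridge) with loss of a C16 proton, which gives the equatorial 6-chloride cis to the lactone oxygen and the 5(16)-methylene.

Step 22
Reactants: 36 6-chloro-5(16)-ene
Product: 37 11,20-diol (C20 = CH2OH analogue of 39)
Conditions: HF·pyridine, pyridine/THF, 0 → 23 °C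
Reagents that add atoms: none
Why: Fluoride cleavage of the silyl ether under buffered conditions that leave the acetates, the lactone and the allylic chloride intact.

Step 23
Reactants: 37 11,20-diol
Product: 39 target acid, via hydroxy aldehyde 38 (not isolated)
Conditions: TEMPO (10 mol %), NaClO2 (2 equiv), NaOCl (2 mol %), MeCN/phosphate buffer (pH 6.7), 35 °C
Reagents that add atoms: sodium chlorite, [Na+].[O-]Cl=O
Why: Zhao's TEMPO/NaOCl/NaClO2 oxidation takes the primary alcohol through the aldehyde to the carboxylic acid without touching the tertiary alcohol, the acetates, the lactone, the allylic chloride or the electron-poor exocyclic alkene, and no stereocentre is affected.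

## Compound list

1 | propanal | CCC=O | starting material
2 | 2,2-dimethoxyacetaldehyde | COC(OC)C=O | starting material
3 | (E)-4,4-dimethoxy-2-methylbut-2-enal | O=C/C(C)=C/C(OC)OC | intermediate
4 | (E)-buta-1,3-dien-1-yl acetate | CC(=O)O/C=C/C=C | starting material
5 | (1S,5S,6R)-5-(dimethoxymethyl)-6-formyl-6-methylcyclohex-2-en-1-yl acetate (14-OAc cis to formyl, C9 acetal trans) | COC(OC)[C@@H]1[C@](C)([C@@H](OC(C)=O)C=CC1)C=O | intermediate
6 | (1S,5S,6S)-5-(dimethoxymethyl)-6-(1-hydroxyethyl)-6-methylcyclohex-2-en-1-yl acetate (C2 epimers) | COC(OC)[C@@H]1[C@](C)([C@@H](OC(C)=O)C=CC1)C(C)O | intermediate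
7 | (1S,5S,6R)-6-acetyl-5-(dimethoxymethyl)-6-methyl-4-oxocyclohex-2-en-1-yl acetate | COC(OC)[C@@H]1[C@](C)([C@@H](OC(C)=O)C=CC1=O)C(C)=O | intermediate
8 | lithium enolate of the methyl ketone of 7 | COC(OC)[C@@H]1[C@](C)([C@@H](OC(C)=O)C=CC1=O)C([O-])=C.[Li+] | intermediate (not isolated)
9 | triethylsilyl enol ether of 7 | COC(OC)[C@@H]1[C@](C)([C@@H](OC(C)=O)C=CC1=O)C(=C)O[Si](CC)(CC)CC | intermediate (not isolated)
10 | (1S,5S,6R)-5-(dimethoxymethyl)-6-methyl-4-oxo-6-[2-(triethylsilyloxy)acetyl]cyclohex-2-en-1-yl acetate | COC(OC)[C@@H]1[C@](C)([C@@H](OC(C)=O)C=CC1=O)C(=O)CO[Si](CC)(CC)CC | intermediate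
11 | (1S,2R,3S)-3-(dimethoxymethyl)-2-methyl-4-oxo-2-[2-(triethylsilyloxy)acetyl]cyclohexyl acetate | COC(OC)[C@@H]1[C@](C)([C@@H](OC(C)=O)CCC1=O)C(=O)CO[Si](CC)(CC)CC | intermediate
12 | 11-methylidene analogue of 11 | COC(OC)[C@@H]1[C@](C)([C@@H](OC(C)=O)CCC1=C)C(=O)CO[Si](CC)(CC)CC | intermediate
13 | ring-A 11,20-diol (11-OH cis to 14-OAc) | COC(OC)[C@@H]1[C@](C)([C@@H](OC(C)=O)CC[C@]1(O)CO)C(=O)CO[Si](CC)(CC)CC | intermediate
14 | 20-O-TBDPS ether of 13 | COC(OC)[C@@H]1[C@](C)([C@@H](OC(C)=O)CC[C@]1(O)CO[Si](c1ccccc1)(c1ccccc1)C(C)(C)C)C(=O)CO[Si](CC)(CC)CC | intermediate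
15 | C9 collidinium N,O-acetal triflate (11-OTES) | COC([n+]1c(C)cc(C)cc1C)[C@@H]1[C@](C)([C@@H](OC(C)=O)CC[C@]1(O[Si](CC)(CC)CC)CO[Si](c1ccccc1)(c1ccccc1)C(C)(C)C)C(=O)CO[Si](CC)(CC)CC.[O-]S(=O)(=O)C(F)(F)F | intermediate (not isolated)
16 | ring-A aldehyde (C9 CHO, 11-OTES, 20-OTBDPS, 14-OAc, C3-OTES ketone) | O=C[C@@H]1[C@](C)([C@@H](OC(C)=O)CC[C@]1(O[Si](CC)(CC)CC)CO[Si](c1ccccc1)(c1ccccc1)C(C)(C)C)C(=O)CO[Si](CC)(CC)CC | intermediate
17 | propanoyl chloride | CCC(=O)Cl | starting material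
18 | (4R)-4-benzyl-3-propanoyl-1,3-oxazolidin-2-one | CCC(=O)N1[C@H](Cc2ccccc2)COC1=O | intermediate
19 | furan-2-carbaldehyde | O=Cc1ccco1 | starting material
20 | (Z)-dibutylboron enolate of 18 | C/C=C(\OB(CCCC)CCCC)N1[C@H](Cc2ccccc2)COC1=O | intermediate (not isolated)
21 | (4R)-4-benzyl-3-[(2R,3R)-3-(furan-2-yl)-3-hydroxy-2-methylpropanoyl]-1,3-oxazolidin-2-one | O[C@@H](c1ccco1)[C@@H](C)C(=O)N1[C@H](Cc2ccccc2)COC1=O | intermediate
22 | (4R)-4-benzyl-3-[(2R,3R,5Z)-3-hydroxy-2-methyl-4,7-dioxohept-5-enoyl]-1,3-oxazolidin-2-one | O=C/C=C\C(=O)[C@H](O)[C@@H](C)C(=O)N1[C@H](Cc2ccccc2)COC1=O | intermediate (not isolated)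
23 | Achmatowicz lactol, (2R)-6-hydroxy-3-oxo-3,6-dihydro-2H-pyran-2-yl propanoyl imide (anomers) | O=C1C=CC(O)O[C@@H]1[C@@H](C)C(=O)N1[C@H](Cc2ccccc2)COC1=O | intermediate
24 | (4R)-4-benzyl-3-[(2R)-2-[(2R,6S)-6-methoxy-3-oxo-3,6-dihydro-2H-pyran-2-yl]propanoyl]-1,3-oxazolidin-2-one | O=C1C=C[C@@H](OC)O[C@@H]1[C@@H](C)C(=O)N1[C@H](Cc2ccccc2)COC1=O | intermediate
25 | lithium C7–C8 enolate of 24 | [Li+].[O-]C1C=C[C@@H](OC)OC=1[C@@H](C)C(=O)N1[C@H](Cc2ccccc2)COC1=O | intermediate (not isolated)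
26 | aldol adduct (8R, 9R carbinol) | O=C1C=C[C@@H](OC)O[C@]1([C@@H](C)C(=O)N1[C@H](Cc2ccccc2)COC1=O)[C@H](O)[C@@H]1[C@](C)([C@@H](OC(C)=O)CC[C@]1(O[Si](CC)(CC)CC)CO[Si](c1ccccc1)(c1ccccc1)C(C)(C)C)C(=O)CO[Si](CC)(CC)CC | intermediate
27 | C9 ketone of 26 | O=C1C=C[C@@H](OC)O[C@]1([C@@H](C)C(=O)N1[C@H](Cc2ccccc2)COC1=O)C(=O)[C@@H]1[C@](C)([C@@H](OC(C)=O)CC[C@]1(O[Si](CC)(CC)CC)CO[Si](c1ccccc1)(c1ccccc1)C(C)(C)C)C(=O)CO[Si](CC)(CC)CC | intermediate
28 | (Z)-C2(OTMS)=C3(OTES) enediol bis-silyl ether of 27 | O=C1C=C[C@@H](OC)O[C@]1([C@@H](C)C(=O)N1[C@H](Cc2ccccc2)COC1=O)C(=O)[C@@H]1[C@](C)([C@@H](OC(C)=O)CC[C@]1(O[Si](CC)(CC)CC)CO[Si](c1ccccc1)(c1ccccc1)C(C)(C)C)/C(O[Si](C)(C)C)=C/O[Si](CC)(CC)CC | intermediate (not isolated)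
29 | bridged tricycle (2,7,9-triketone, C5=C6, 3-OTES, 11-OTES) | O=C1C=C[C@H]2O[C@]1([C@@H](C)C(=O)N1[C@H](Cc4ccccc4)COC1=O)C(=O)[C@@H]3[C@](C)([C@@H](OC(C)=O)CC[C@]3(O[Si](CC)(CC)CC)CO[Si](c3ccccc3)(c3ccccc3)C(C)(C)C)C(=O)[C@@H]2O[Si](CC)(CC)CC | intermediate
30 | lithium C6–C7 enolate of the 5-methyl adduct of 29 | [Li+].[O-]C1=CC(C)[C@H]2O[C@]1([C@@H](C)C(=O)N1[C@H](Cc4ccccc4)COC1=O)C(=O)[C@@H]3[C@](C)([C@@H](OC(C)=O)CC[C@]3(O[Si](CC)(CC)CC)CO[Si](c3ccccc3)(c3ccccc3)C(C)(C)C)C(=O)[C@@H]2O[Si](CC)(CC)CC | intermediate (not isolated)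
31 | 5-methyl enone, 3,11-bis-TES ether | O=C1C=C(C)[C@H]2O[C@]1([C@@H](C)C(=O)N1[C@H](Cc4ccccc4)COC1=O)C(=O)[C@@H]3[C@](C)([C@@H](OC(C)=O)CC[C@]3(O[Si](CC)(CC)CC)CO[Si](c3ccccc3)(c3ccccc3)C(C)(C)C)C(=O)[C@@H]2O[Si](CC)(CC)CC | intermediate (not isolated)
32 | 5-methyl enone 3,11-diol | O=C1C=C(C)[C@H]2O[C@]1([C@@H](C)C(=O)N1[C@H](Cc4ccccc4)COC1=O)C(=O)[C@@H]3[C@](C)([C@@H](OC(C)=O)CC[C@]3(O)CO[Si](c3ccccc3)(c3ccccc3)C(C)(C)C)C(=O)[C@@H]2O | intermediate
33 | 2,3,7,9,11-pentaol imide (C2, C7, C9 as in 39) | O[C@H]1C=C(C)[C@H]2O[C@]1([C@@H](C)C(=O)N1[C@H](Cc4ccccc4)COC1=O)[C@@H](O)[C@@H]3[C@](C)([C@@H](OC(C)=O)CC[C@]3(O)CO[Si](c3ccccc3)(c3ccccc3)C(C)(C)C)[C@@H](O)[C@@H]2O | intermediate (not isolated)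
34 | lactone 2,3,9,11-tetraol (14-OAc, 20-OTBDPS, C5=C6 with C16 methyl) | CC1[C@H]2O[C@]3([C@@H](C)C(=O)O[C@H]3C=1)[C@@H](O)[C@@H]1[C@](C)([C@@H](OC(C)=O)CC[C@]1(O)CO[Si](c1ccccc1)(c1ccccc1)C(C)(C)C)[C@@H](O)[C@@H]2O | intermediate
35 | 2,3,9,14-tetraacetate of 34 | CC1[C@H]2O[C@]3([C@@H](C)C(=O)O[C@H]3C=1)[C@@H](OC(C)=O)[C@@H]1[C@](C)([C@@H](OC(C)=O)CC[C@]1(O)CO[Si](c1ccccc1)(c1ccccc1)C(C)(C)C)[C@@H](OC(C)=O)[C@@H]2OC(C)=O | intermediate
36 | 6-chloro-5(16)-ene, 20-O-TBDPS | C=C1[C@H]2O[C@]3([C@@H](C)C(=O)O[C@H]3[C@H]1Cl)[C@@H](OC(C)=O)[C@@H]1[C@](C)([C@@H](OC(C)=O)CC[C@]1(O)CO[Si](c1ccccc1)(c1ccccc1)C(C)(C)C)[C@@H](OC(C)=O)[C@@H]2OC(C)=O | intermediate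
37 | 11,20-diol (C20 CH2OH) | C=C1[C@H]2O[C@]3([C@@H](C)C(=O)O[C@H]3[C@H]1Cl)[C@@H](OC(C)=O)[C@@H]1[C@](C)([C@@H](OC(C)=O)CC[C@]1(O)CO)[C@@H](OC(C)=O)[C@@H]2OC(C)=O | intermediate
38 | 11-hydroxy-20-aldehyde | C=C1[C@H]2O[C@]3([C@@H](C)C(=O)O[C@H]3[C@H]1Cl)[C@@H](OC(C)=O)[C@@H]1[C@](C)([C@@H](OC(C)=O)CC[C@]1(O)C=O)[C@@H](OC(C)=O)[C@@H]2OC(C)=O | intermediate (not isolated)
39 | CNP0186125.1 (1R,2R,3R,4R,6S,7R,8R,9S,10S,11R,14S,17R) | C=C1[C@H]2O[C@]3([C@@H](C)C(=O)O[C@H]3[C@H]1Cl)[C@@H](OC(C)=O)[C@@H]1[C@](C)([C@@H](OC(C)=O)CC[C@]1(O)C(=O)O)[C@@H](OC(C)=O)[C@@H]2OC(C)=O | target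

## Step count and risks

Total steps: 23. Longest linear sequence: 19 (steps 1–10, then 15–23); the pyranone arm (steps 11–14) is convergent.

Steps most likely to fail:

**Step 17 (the proposed new bridging cyclisation).** The eight-membered ring closure may be slow, or the enol silane may react elsewhere. Fallback with known chemistry, from 27 back to 29: the anomeric methyl acetal of 27 is oxidised to the lactone with mCPBA/BF3·OEt2 (Grieco oxidation of lactol ethers) to give the pyran-3,6-dione keto-lactone F1. LiHMDS (THF, −78 °C) then forms the C2 enolate, which adds to the lactone carbonyl in a Claisen-type closure to give the bridged hemiketal F2. Et3SiH/BF3·OEt2 (Kishi reductive C-glycosidation) removes the anomeric hydroxyl, with hydride delivered from the only open face, and gives 29.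

**Step 19 (relay of three directed reductions).** The enone carbonyl at C7 may not be reduced through the 9-OH relay, or may be reduced from the wrong face. Fallback, from 32 back to 34: L-Selectride (THF, −78 °C) reduces all three ketones from their exposed faces, which should give the correct C2 and C9 carbinols but the C7-epimeric allylic alcohol, the 7-epi pentaol imide F3. LiOH/H2O2 cleaves the auxiliary to the seco acid F4 (a 14-acetate lost here is restored in step 20). Intramolecular Mitsunobu lactonisation (PPh3, DIAD, THF) inverts C7 and gives 34.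

**Step 21 (ene chlorination).** The alkene is deactivated by two allylic oxygens, and regio- or facial selectivity may be poor. Fallback, from 35 back to 36: SeO2/t-BuOOH oxidises the C16 methyl (the allylic CH3 on the more substituted alkene terminus) to the primary allylic alcohol F5. SOCl2 in Et2O at −20 °C then delivers chloride to C6 with allylic transposition (SNi′), forming the 5(16)-methylene and giving 36.

## Further compounds

F1 | step 17 | keto-lactone (C4 lactone carbonyl, pyran-3,6-dione) from 27 | O=C1C=CC(=O)O[C@]1([C@@H](C)C(=O)N1[C@H](Cc2ccccc2)COC1=O)C(=O)[C@@H]1[C@](C)([C@@H](OC(C)=O)CC[C@]1(O[Si](CC)(CC)CC)CO[Si](c1ccccc1)(c1ccccc1)C(C)(C)C)C(=O)CO[Si](CC)(CC)CC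
F2 | step 17 | bridged C4 hemiketal of 29 | O=C1C=C[C@@]2(O)O[C@]1([C@@H](C)C(=O)N1[C@H](Cc4ccccc4)COC1=O)C(=O)[C@@H]3[C@](C)([C@@H](OC(C)=O)CC[C@]3(O[Si](CC)(CC)CC)CO[Si](c3ccccc3)(c3ccccc3)C(C)(C)C)C(=O)[C@@H]2O[Si](CC)(CC)CC
F3 | step 19 | 7-epi pentaol imide | O[C@@H]1C=C(C)[C@H]2O[C@]1([C@@H](C)C(=O)N1[C@H](Cc4ccccc4)COC1=O)[C@@H](O)[C@@H]3[C@](C)([C@@H](OC(C)=O)CC[C@]3(O)CO[Si](c3ccccc3)(c3ccccc3)C(C)(C)C)[C@@H](O)[C@@H]2O
F4 | step 19 | 7-epi seco acid | O[C@@H]1C=C(C)[C@H]2O[C@]1([C@@H](C)C(=O)O)[C@@H](O)[C@@H]3[C@](C)([C@@H](OC(C)=O)CC[C@]3(O)CO[Si](c3ccccc3)(c3ccccc3)C(C)(C)C)[C@@H](O)[C@@H]2O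
F5 | step 21 | C16 allylic alcohol of 35 | OCC1[C@H]2O[C@]3([C@@H](C)C(=O)O[C@H]3C=1)[C@@H](OC(C)=O)[C@@H]1[C@](C)([C@@H](OC(C)=O)CC[C@]1(O)CO[Si](c1ccccc1)(c1ccccc1)C(C)(C)C)[C@@H](OC(C)=O)[C@@H]2OC(C)=O
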